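Readings and results come from a simulation with made-up constants; scatter was added.

The amber run and the teal run were charged 4.00 times apart in substrate, so I began by asking what that difference had changed.

| flask | substrate | remark | time |
|---|---|---|---|
| amber | 0.50 M | run made earlier |  |
| teal | 2 M | run made earlier |  |
| flask | 1.0 M |  | 5.0 h |

| run | time / h | isomer of the product A / % | target / % |
|---|---|---|---|
| amber | 0.667 | 5.7 | 29.7 |
| amber | 1.33 | 12.7 | 30.5 |
| amber | 2.00 | 18.3 | 27.3 |
| amber | 3.00 | 25.8 | 23.9 |
| amber | 4.00 | 32.7 | 21.0 |
| amber | 5.00 | 37.9 | 18.7 |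
| teal | 0.417 | 3.2 | 25.7 |
| teal | 0.667 | 5.7 | 29.9 |
| teal | 1.00 | 8.9 | 31.6 |
| teal | 1.33 | 12.4 | 30.2 |
| teal | 2.00 | 18.7 | 28.0 |
| teal | 3.00 | 26.5 | 23.7 |
| teal | 5.00 | 37.9 | 18.3 |

(readings scatter by 0.3 percentage points)



1. share of isomer of the product A in isomer of the product A plus target at 50 s
2. share of isomer of the product A in isomer of the product A plus target at 5.0 h

At 5.00 h, amber had 43.4% of its charge in neither c(target) nor c(isomer of the product A), and I carried this gap in the mass balance as the fraction left. Teal gave 43.8% at the same time, a difference of 0.4 percentage points with each reading good to 0.3 points. So I took the fraction left as independent of charge for this flask at 1.0 M, which lies between the two runs. The share at 5.0 h is then c(isomer of the product A) over what the fraction left leaves, and amber gave 67.0%. But 50 s lies far before any reading. The earliest, teal at 0.417 h, gave 11.1%, and I committed to no figure below it.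

The forecast, reasoning “so all steps behave as first order”, gave 4.5% and 67.2%.

The flask gave 0.358% at 50 s and 67.0% at 5.0 h, both within the forecast's margins.

    substrate ⇌ other conformer (K = 0.402, k = 1.25 × 10⁻⁴ s⁻¹)
    substrate ⇌ target (K = 0.882, k = 3.15 × 10⁻⁴ s⁻¹)
    other conformer → isomer of the product A (k = 3.62 × 10⁻⁴ s⁻¹)
    other conformer ⇌ dormant form (K = 0.390, k = 1.58 × 10⁻⁴ s⁻¹)
    target ⇌ isomer of the product B (K = 0.920, k = 9.09 × 10⁻⁵ s⁻¹)

Its fraction left at 5.0 h was 42.9%, close to amber's 43.4%, with substrate at 19.6% and isomer of the product B at 17.7% of the charge. The fraction left gives the sum of the two and not their split, so what could show the forecast wrong at 5.0 h was a run whose split moved with the charge. The neighbour flask at 0.25 M had a fraction left of 42.9% and a share of 67.0%.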